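**Retrosynthetic overview**
1. The plan rests on the trans-2-aryl-3-(hydroxymethyl)-2,3-dihydrobenzofuran (fused arene ring C, pendant guaiacyl ring D). Its C2–C3 bond carries both ring stereocentres. C2 is bonded to ring oxygen O1 and to ring D, so its C–H is strongly hydridic. C2–C3 is therefore cut back to an aryl(diazo)acetate carbon (C3) and an ortho O–CH2–aryl ether (C2).
2. The last C–C bond made is Cα–CH2(ring C) of the trans-dibenzylbutyrolactone, from a β-benzyl lactone enolate and a dihydrobenzofuran benzylic bromide.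
3. In the lactone half, the Cβ–CH2(ring B) bond comes from auxiliary-controlled alkylation of a succinyl imide. The C7–C8 bond of the 1,3-diol wing comes from an anti-aldol of an arylacetyl imide with O-benzylvanillin.
4. Both halves diverge from one arylacetate, made from 5-iodovanillin, O-benzylvanillyl alcohol and methyl bromoacetate. Its benzylic ether is the insertion site in one half and a hydrogenolysable phenol protecting group in the other.
5. Ring order: dihydrobenzofuran oxygen ring (step 6), temporary 1,3-dioxane (step 15), butyrolactone (step 21).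

Key step: step 6

Abbreviations:
- BVB = 4-benzyloxy-3-methoxybenzyl (BVB-oxy = ArCH2O–); TBS = tert-butyldimethylsilyl (TBSO-methyl = CH2OTBS); TMS = trimethylsilyl.
- p-ABSA = 4-acetamidobenzenesulfonyl azide.
- Rh2(R-PTTL)4 = dirhodium tetrakis[N-phthaloyl-(R)-tert-leucinate]; Rh2(DOSP)4 = dirhodium tetrakis[N-(4-dodecylbenzenesulfonyl)prolinate].
- Diol wing: C7 = carbinol carbon, C8 = carbon bearing ring B, C9 = CH2OH. Ring A = guaiacyl ring of the wing; ring B = central arene of the wing.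

Assumption: the sense of induction known for phthaloyl-tert-leucinate dirhodium catalysts on simpler 2-(benzyloxy)phenyl diazoacetates (S ligands lead to 2R) is taken to hold here, so the R-ligand catalyst is used for 2S; both antipodes are commercial.

**Route**

Step 1
Reactants: 1 5-iodovanillin; 2 4-benzyloxy-3-methoxybenzyl alcohol
Product: 3 4-(BVB-oxy)-3-iodo-5-methoxybenzaldehyde
Conditions: PPh3, DIAD, THF, 0 °C to rt
Reagents that add atoms: none
Why: Mitsunobu etherification, in which the acidic phenol of 1 displaces the primary benzylic alkoxyphosphonium ion made from 2 under neutral conditions, so the future C2 methylene and ring D arrive in one step without a labile benzylic halide.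

Step 2
Reactants: 3 4-(BVB-oxy)-3-iodo-5-methoxybenzaldehyde
Product: 4 [4-(BVB-oxy)-3-iodo-5-methoxyphenyl]methanol
Conditions: NaBH4, MeOH–THF, 0 °C
Reagents that add atoms: none
Why: Borohydride reduction of the aryl aldehyde, to which the aryl iodide and the benzylic ethers are inert.

Step 3
Reactants: 4 [4-(BVB-oxy)-3-iodo-5-methoxyphenyl]methanol
Product: 5 2-(BVB-oxy)-1-iodo-3-methoxy-5-(TBSO-methyl)benzene
Conditions: TBSCl, imidazole, DMF, rt
Reagents that add atoms: tert-butyldimethylsilyl chloride, CC(C)(C)[Si](C)(C)Cl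
Why: Imidazole-promoted silylation of the only hydroxyl group gives a fluoride-labile handle that is orthogonal to all benzyl-type ethers and to the later acetonide.

Step 4
Reactants: 5 2-(BVB-oxy)-1-iodo-3-methoxy-5-(TBSO-methyl)benzene; 6 methyl bromoacetate
Product: 8 methyl 2-[2-(BVB-oxy)-3-methoxy-5-(TBSO-methyl)phenyl]acetate, via bromozinc ester enolate 7 (not isolated)
Conditions: activated Zn dust, THF, 40 °C; then 5, Pd2(dba)3 (2.5 mol %), XPhos (6 mol %), THF, 50 °C
Reagents that add atoms: zinc dust, [Zn] (ends in 7 only)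
Why: Negishi-type α-arylation of a Reformatsky reagent (oxidative addition of the aryl iodide to zerovalent palladium, transmetalation from zinc, reductive elimination) installs the CH2CO2Me group under nearly neutral conditions that spare the silyl ether, which a hot chloride-mediated decarboxylation would not.

Step 5
Reactants: 8 methyl 2-[2-(BVB-oxy)-3-methoxy-5-(TBSO-methyl)phenyl]acetate
Product: 9 methyl 2-diazo-2-[2-(BVB-oxy)-3-methoxy-5-(TBSO-methyl)phenyl]acetate
Conditions: p-ABSA, DBU, MeCN, 0 °C to rt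
Reagents that add atoms: 4-acetamidobenzenesulfonyl azide, CC(=O)Nc1ccc(cc1)S(=O)(=O)N=[N+]=[N-]
Why: Regitz diazo transfer, in which DBU deprotonates the benzylic ester position and the enolate takes N2 from the sulfonyl azide, the standard entry to aryl diazoacetates.

Step 6
Reactants: 9 methyl 2-diazo-2-[2-(BVB-oxy)-3-methoxy-5-(TBSO-methyl)phenyl]acetate
Product: 11 methyl (2S,3S)-trans-2-(4-benzyloxy-3-methoxyphenyl)-7-methoxy-5-(TBSO-methyl)-2,3-dihydrobenzofuran-3-carboxylate, via cis ester 10 (not isolated)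
Conditions: Rh2(R-PTTL)4 (1 mol %), toluene, −60 °C, slow addition of 9; then NaOMe (0.3 equiv), MeOH, −60 °C to rt
Reagents that add atoms: none
Why: Loss of N2 from 9 at a free axial site of the divalent rhodium dimer gives an electrophilic donor–acceptor carbene whose carbon (future C3) accepts the hydridic hydrogen of the neighbouring O–CH2–aryl group while the C2–C3 bond forms in the same concerted but asynchronous three-centre event, which is the known dirhodium-catalysed intramolecular C–H insertion of 2-(benzyloxy)aryl diazoacetates to 2-aryl-2,3-dihydrobenzofuran-3-carboxylates. The oxygen ring closes as a 1,5-insertion over the atoms C3, C3a, C7a, O1 and C2, the ring size such carbenes prefer. C2 is set by the catalyst, because the phthalimido walls of the four R-configured tert-leucinate ligands allow only one of the two enantiotopic benzylic hydrogens to reach the carbene, which should give 2S. C3 is first formed cis to the aryl group under kinetic control (10) and is then turned over by catalytic methoxide through the planar ester enolate into the less crowded trans ester 11. C2 should survive this, since expulsion of the ring aryloxide from the C3 enolate would be the reverse of a 5-endo-trig closure with poor orbital overlap, and the benzyl ether on ring D (chosen instead of a base-labile silyl ether) shuts off any quinone methide pathway. The step needs site selectivity, and the substrate secures it: only this methylene lies within 1,5 reach and it is activated twice (α-oxygen, electron-rich arene), whereas the OCH3, OCH2Ph and CH2OSi hydrogens could react only between molecules, which slow addition at low temperature suppresses.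

Step 7
Reactants: 11 methyl (2S,3S)-trans-2-(4-benzyloxy-3-methoxyphenyl)-7-methoxy-5-(TBSO-methyl)-2,3-dihydrobenzofuran-3-carboxylate
Product: 12 [(2S,3R)-trans-2-(4-benzyloxy-3-methoxyphenyl)-7-methoxy-5-(TBSO-methyl)-2,3-dihydrobenzofuran-3-yl]methanol
Conditions: LiAlH4, THF, 0 °C
Reagents that add atoms: none
Why: Hydride reduction of the ester to the primary alcohol ends the acidity of C3–H, so that C3 can no longer epimerise, and leaves silyl and benzyl ethers untouched.

Step 8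
Reactants: 12 [(2S,3R)-trans-2-(4-benzyloxy-3-methoxyphenyl)-7-methoxy-5-(TBSO-methyl)-2,3-dihydrobenzofuran-3-yl]methanol
Product: 13 (2S,3R)-3-(benzyloxymethyl)-2-(4-benzyloxy-3-methoxyphenyl)-7-methoxy-5-(TBSO-methyl)-2,3-dihydrobenzofuran
Conditions: NaH, BnBr, Bu4NI (cat.), THF–DMF, 0 °C to rt
Reagents that add atoms: benzyl bromide, BrCc1ccccc1
Why: Williamson etherification of the primary alkoxide, benzyl being chosen because it withstands fluoride, enolates and aqueous acid and leaves in the final hydrogenolysis.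

Step 9
Reactants: 13 (2S,3R)-3-(benzyloxymethyl)-2-(4-benzyloxy-3-methoxyphenyl)-7-methoxy-5-(TBSO-methyl)-2,3-dihydrobenzofuran
Product: 14 [(2S,3R)-3-(benzyloxymethyl)-2-(4-benzyloxy-3-methoxyphenyl)-7-methoxy-2,3-dihydrobenzofuran-5-yl]methanol
Conditions: Bu4NF, THF, 0 °C to rt
Reagents that add atoms: none
Why: Fluoride-mediated desilylation driven by the strong Si–F bond frees only the ring C benzylic alcohol, because 13 holds no other silyl group.

Step 10
Reactants: 14 [(2S,3R)-3-(benzyloxymethyl)-2-(4-benzyloxy-3-methoxyphenyl)-7-methoxy-2,3-dihydrobenzofuran-5-yl]methanol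
Product: 15 (2S,3R)-3-(benzyloxymethyl)-2-(4-benzyloxy-3-methoxyphenyl)-5-(bromomethyl)-7-methoxy-2,3-dihydrobenzofuran
Conditions: CBr4, PPh3, CH2Cl2, 0 °C
Reagents that add atoms: carbon tetrabromide, BrC(Br)(Br)Br
Why: Appel bromination (SN2 by bromide on the alkoxyphosphonium ion) gives the electron-rich benzylic bromide under neutral conditions, to be used without storage.

Step 11
Reactants: 8 methyl 2-[2-(BVB-oxy)-3-methoxy-5-(TBSO-methyl)phenyl]acetate
Product: 16 2-[2-(BVB-oxy)-3-methoxy-5-(TBSO-methyl)phenyl]acetic acid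
Conditions: LiOH, THF–MeOH–H2O, rt; then 1 M HCl to pH 4, 0 °C
Reagents that add atoms: lithium hydroxide, [Li+].[OH-]
Why: Saponification of the unhindered methyl ester, to which the primary alkyl silyl ether and all benzylic ethers are stable.

Step 12
Reactants: 16 2-[2-(BVB-oxy)-3-methoxy-5-(TBSO-methyl)phenyl]acetic acid; 17 (S)-4-benzyl-1,3-oxazolidin-2-one
Product: 19 (S)-4-benzyl-3-{2-[2-(BVB-oxy)-3-methoxy-5-(TBSO-methyl)phenyl]acetyl}-1,3-oxazolidin-2-one, via mixed pivalic anhydride 18 (not isolated)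
Conditions: PivCl, Et3N, THF, −20 °C; then 17, LiCl, −20 °C to rt
Reagents that add atoms: pivaloyl chloride, CC(C)(C)C(=O)Cl (ends in 18 only)
Why: N-acylation of the oxazolidinone by the mixed anhydride under LiCl/Et3N activation attaches the auxiliary without strong base, attack going to the less hindered arylacetyl carbonyl.

Step 13
Reactants: 19 (S)-4-benzyl-3-{2-[2-(BVB-oxy)-3-methoxy-5-(TBSO-methyl)phenyl]acetyl}-1,3-oxazolidin-2-one; 20 4-benzyloxy-3-methoxybenzaldehyde
Product: 21 (S)-4-benzyl-3-{(2R,3S)-3-(4-benzyloxy-3-methoxyphenyl)-2-[2-(BVB-oxy)-3-methoxy-5-(TBSO-methyl)phenyl]-3-(trimethylsilyloxy)propanoyl}-1,3-oxazolidin-2-one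
Conditions: MgCl2 (20 mol %), Et3N, TMSCl, EtOAc, rt
Reagents that add atoms: chlorotrimethylsilane, C[Si](C)(C)Cl
Why: Magnesium-halide-catalysed Evans anti-aldol, in which soft enolisation gives the magnesium-chelated Z-enolate that adds to the non-enolisable aromatic aldehyde on the face away from the auxiliary benzyl group (sets C8, 2R in the imide) with anti topicity (sets C7, 3S), while silylation of the aldolate by TMSCl makes the addition irreversible and releases the catalyst.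

Step 14
Reactants: 21 (S)-4-benzyl-3-{(2R,3S)-3-(4-benzyloxy-3-methoxyphenyl)-2-[2-(BVB-oxy)-3-methoxy-5-(TBSO-methyl)phenyl]-3-(trimethylsilyloxy)propanoyl}-1,3-oxazolidin-2-one
Product: 23 (1S,2S)-1-(4-benzyloxy-3-methoxyphenyl)-2-[2-(BVB-oxy)-3-methoxy-5-(TBSO-methyl)phenyl]propane-1,3-diol, via trimethylsilyl ether alcohol 22 (not isolated)
Conditions: LiBH4, THF, 0 °C to rt; aqueous work-up; then K2CO3 (cat.), MeOH, rt
Reagents that add atoms: none
Why: Reductive removal of the auxiliary by borohydride attack on the exocyclic imide carbonyl (the silyl ether blocks retro-aldol cleavage) followed by carbonate-catalysed methanolysis of the labile TMS ether gives the anti diol without touching C7 or C8.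

Step 15
Reactants: 23 (1S,2S)-1-(4-benzyloxy-3-methoxyphenyl)-2-[2-(BVB-oxy)-3-methoxy-5-(TBSO-methyl)phenyl]propane-1,3-diol
Product: 24 (4S,5S)-4-(4-benzyloxy-3-methoxyphenyl)-5-[2-(BVB-oxy)-3-methoxy-5-(TBSO-methyl)phenyl]-2,2-dimethyl-1,3-dioxane
Conditions: 2,2-dimethoxypropane, PPTS (cat.), CH2Cl2, rt
Reagents that add atoms: 2,2-dimethoxypropane, COC(C)(C)OC
Why: Acid-catalysed transketalisation ties the anti 1,3-diol into a chair dioxane with both aryl groups equatorial, a group stable to fluoride, hydride and strong base.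

Step 16
Reactants: 24 (4S,5S)-4-(4-benzyloxy-3-methoxyphenyl)-5-[2-(BVB-oxy)-3-methoxy-5-(TBSO-methyl)phenyl]-2,2-dimethyl-1,3-dioxane
Product: 25 {4-(BVB-oxy)-3-[(4S,5S)-4-(4-benzyloxy-3-methoxyphenyl)-2,2-dimethyl-1,3-dioxan-5-yl]-5-methoxyphenyl}methanol
Conditions: Bu4NF, THF, 0 °C to rt
Reagents that add atoms: none
Why: Fluoride-mediated desilylation removes the single silyl group, while acetonide and benzylic ethers are inert.

Step 17
Reactants: 25 {4-(BVB-oxy)-3-[(4S,5S)-4-(4-benzyloxy-3-methoxyphenyl)-2,2-dimethyl-1,3-dioxan-5-yl]-5-methoxyphenyl}methanol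
Product: 26 (4S,5S)-4-(4-benzyloxy-3-methoxyphenyl)-5-[5-(bromomethyl)-2-(BVB-oxy)-3-methoxyphenyl]-2,2-dimethyl-1,3-dioxane
Conditions: CBr4, PPh3, 2,6-lutidine, CH2Cl2, 0 °C
Reagents that add atoms: carbon tetrabromide, BrC(Br)(Br)Br
Why: Appel bromination of the primary benzylic alcohol, buffered with lutidine so that traces of acid cannot open the acetonide.

Step 18
Reactants: 27 4-tert-butoxy-4-oxobutanoic acid; 28 (R)-4-benzyl-1,3-oxazolidin-2-one
Product: 30 tert-butyl 4-[(R)-4-benzyl-2-oxo-1,3-oxazolidin-3-yl]-4-oxobutanoate, via mixed pivalic anhydride 29 (not isolated)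
Conditions: PivCl, Et3N, THF, −20 °C; then 28, LiCl, −20 °C to rt
Reagents that add atoms: pivaloyl chloride, CC(C)(C)C(=O)Cl (ends in 29 only)
Why: N-acylation of the oxazolidinone through the mixed anhydride, as in step 12, gives the chiral succinate building block.

Step 19
Reactants: 30 tert-butyl 4-[(R)-4-benzyl-2-oxo-1,3-oxazolidin-3-yl]-4-oxobutanoate; 26 (4S,5S)-4-(4-benzyloxy-3-methoxyphenyl)-5-[5-(bromomethyl)-2-(BVB-oxy)-3-methoxyphenyl]-2,2-dimethyl-1,3-dioxane
Product: 31 tert-butyl (3R)-4-[(R)-4-benzyl-2-oxo-1,3-oxazolidin-3-yl]-3-{4-(BVB-oxy)-3-[(4S,5S)-4-(4-benzyloxy-3-methoxyphenyl)-2,2-dimethyl-1,3-dioxan-5-yl]-5-methoxybenzyl}-4-oxobutanoate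
Conditions: 30 (1.3 equiv), NaHMDS, THF, −78 °C; then 26, −78 to −30 °C
Reagents that add atoms: none
Why: Evans asymmetric alkylation, in which the chelated sodium Z-enolate of the imide (formed in preference to the tert-butyl ester enolate) is benzylated on the face opposite the auxiliary benzyl group and so sets the future lactone Cβ as R.

Step 20
Reactants: 31 tert-butyl (3R)-4-[(R)-4-benzyl-2-oxo-1,3-oxazolidin-3-yl]-3-{4-(BVB-oxy)-3-[(4S,5S)-4-(4-benzyloxy-3-methoxyphenyl)-2,2-dimethyl-1,3-dioxan-5-yl]-5-methoxybenzyl}-4-oxobutanoate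
Product: 32 tert-butyl (3R)-3-{4-(BVB-oxy)-3-[(4S,5S)-4-(4-benzyloxy-3-methoxyphenyl)-2,2-dimethyl-1,3-dioxan-5-yl]-5-methoxybenzyl}-4-hydroxybutanoate
Conditions: LiBH4, THF, 0 °C
Reagents that add atoms: none
Why: Chemoselective borohydride reduction of the activated imide carbonyl to the primary alcohol, the hindered tert-butyl ester being much slower to react.

Step 21
Reactants: 32 tert-butyl (3R)-3-{4-(BVB-oxy)-3-[(4S,5S)-4-(4-benzyloxy-3-methoxyphenyl)-2,2-dimethyl-1,3-dioxan-5-yl]-5-methoxybenzyl}-4-hydroxybutanoate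
Product: 33 (4R)-4-{4-(BVB-oxy)-3-[(4S,5S)-4-(4-benzyloxy-3-methoxyphenyl)-2,2-dimethyl-1,3-dioxan-5-yl]-5-methoxybenzyl}oxolan-2-one
Conditions: KOt-Bu (0.2 equiv), THF, 0 °C
Reagents that add atoms: none
Why: Base-catalysed lactonisation (5-exo-trig intramolecular transesterification with loss of tert-butoxide, which carries the chain) closes the butyrolactone without the acid usually used on tert-butyl esters, which would endanger the acetonide, and Cβ is not epimerisable.

Step 22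
Reactants: 33 (4R)-4-{4-(BVB-oxy)-3-[(4S,5S)-4-(4-benzyloxy-3-methoxyphenyl)-2,2-dimethyl-1,3-dioxan-5-yl]-5-methoxybenzyl}oxolan-2-one; 15 (2S,3R)-3-(benzyloxymethyl)-2-(4-benzyloxy-3-methoxyphenyl)-5-(bromomethyl)-7-methoxy-2,3-dihydrobenzofuran
Product: 34 (3R,4R)-3-{[(2S,3R)-3-(benzyloxymethyl)-2-(4-benzyloxy-3-methoxyphenyl)-7-methoxy-2,3-dihydrobenzofuran-5-yl]methyl}-4-{4-(BVB-oxy)-3-[(4S,5S)-4-(4-benzyloxy-3-methoxyphenyl)-2,2-dimethyl-1,3-dioxan-5-yl]-5-methoxybenzyl}oxolan-2-one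
Conditions: LiHMDS, THF, −78 °C; then 15, DMPU, −78 to −40 °C
Reagents that add atoms: none
Why: Lactone enolate alkylation as used for dibenzylbutyrolactone lignans, in which the bromide approaches the lithium enolate anti to the β-benzyl group and sets Cα as R (trans, also the thermodynamic isomer); material from any minor enantiomer of 15 becomes a diastereomer here and can be removed by chromatography.

Step 23
Reactants: 34 (3R,4R)-3-{[(2S,3R)-3-(benzyloxymethyl)-2-(4-benzyloxy-3-methoxyphenyl)-7-methoxy-2,3-dihydrobenzofuran-5-yl]methyl}-4-{4-(BVB-oxy)-3-[(4S,5S)-4-(4-benzyloxy-3-methoxyphenyl)-2,2-dimethyl-1,3-dioxan-5-yl]-5-methoxybenzyl}oxolan-2-one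
Product: 35 (3R,4R)-3-{[(2S,3R)-3-(benzyloxymethyl)-2-(4-benzyloxy-3-methoxyphenyl)-7-methoxy-2,3-dihydrobenzofuran-5-yl]methyl}-4-{4-(BVB-oxy)-3-[(1S,2S)-1-(4-benzyloxy-3-methoxyphenyl)-1,3-dihydroxypropan-2-yl]-5-methoxybenzyl}oxolan-2-one
Conditions: AcOH–THF–H2O (4:1:1), rt to 35 °C
Reagents that add atoms: none
Why: Mild acid-catalysed acetal hydrolysis proceeds through the acetal-carbon oxocarbenium ion and not through a C7 cation, and with all phenols still etherified neither a quinone methide nor attack of the ring B oxygen on C7 is possible.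

Step 24
Reactants: 35 (3R,4R)-3-{[(2S,3R)-3-(benzyloxymethyl)-2-(4-benzyloxy-3-methoxyphenyl)-7-methoxy-2,3-dihydrobenzofuran-5-yl]methyl}-4-{4-(BVB-oxy)-3-[(1S,2S)-1-(4-benzyloxy-3-methoxyphenyl)-1,3-dihydroxypropan-2-yl]-5-methoxybenzyl}oxolan-2-one
Product: 36 CNP0199264.2, (3R,4R)-4-{4-hydroxy-3-[(1S,2S)-1,3-dihydroxy-1-(4-hydroxy-3-methoxyphenyl)propan-2-yl]-5-methoxybenzyl}-3-{[(2S,3R)-2-(4-hydroxy-3-methoxyphenyl)-3-(hydroxymethyl)-7-methoxy-2,3-dihydrobenzofuran-5-yl]methyl}oxolan-2-one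
Conditions: H2 (1 atm), 10% Pd/C, EtOAc–EtOH, rt, stopped at full uptake
Reagents that add atoms: none
Why: Catalytic hydrogenolysis cleaves the five unhindered primary benzylic C–O bonds (three phenyl-CH2–O–aryl bonds, the BVB–O bond to ring B and the alkyl benzyl ether) faster than the hindered secondary C7–OH and C2–O1 bonds under neutral conditions, as in the usual debenzylation of arylpropanediol lignin models.

**Compound list**
1 | 5-iodovanillin | COc1cc(C=O)cc(I)c1O | starting material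
2 | 4-benzyloxy-3-methoxybenzyl alcohol | COc1cc(CO)ccc1OCc1ccccc1 | starting material
3 | 4-(BVB-oxy)-3-iodo-5-methoxybenzaldehyde | COc1cc(C=O)cc(I)c1OCc1ccc(OCc2ccccc2)c(OC)c1 | intermediate
4 | [4-(BVB-oxy)-3-iodo-5-methoxyphenyl]methanol | COc1cc(CO)cc(I)c1OCc1ccc(OCc2ccccc2)c(OC)c1 | intermediate
5 | 2-(BVB-oxy)-1-iodo-3-methoxy-5-(TBSO-methyl)benzene | COc1cc(CO[Si](C)(C)C(C)(C)C)cc(I)c1OCc1ccc(OCc2ccccc2)c(OC)c1 | intermediate
6 | methyl bromoacetate | COC(=O)CBr | starting material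
7 | bromo(2-methoxy-2-oxoethyl)zinc | COC(=O)C[Zn]Br | intermediate
8 | methyl 2-[2-(BVB-oxy)-3-methoxy-5-(TBSO-methyl)phenyl]acetate | COC(=O)Cc1cc(CO[Si](C)(C)C(C)(C)C)cc(OC)c1OCc1ccc(OCc2ccccc2)c(OC)c1 | intermediate
9 | methyl 2-diazo-2-[2-(BVB-oxy)-3-methoxy-5-(TBSO-methyl)phenyl]acetate | COC(=O)C(=[N+]=[N-])c1cc(CO[Si](C)(C)C(C)(C)C)cc(OC)c1OCc1ccc(OCc2ccccc2)c(OC)c1 | intermediate
10 | methyl (2S,3R)-cis-2-(4-benzyloxy-3-methoxyphenyl)-7-methoxy-5-(TBSO-methyl)-2,3-dihydrobenzofuran-3-carboxylate | CC(C)(C)[Si](C)(C)OCc1cc(OC)c2c(c1)[C@@H](C(=O)OC)[C@@H](c1ccc(OCc3ccccc3)c(OC)c1)O2 | intermediate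
11 | methyl (2S,3S)-trans-2-(4-benzyloxy-3-methoxyphenyl)-7-methoxy-5-(TBSO-methyl)-2,3-dihydrobenzofuran-3-carboxylate | CC(C)(C)[Si](C)(C)OCc1cc(OC)c2c(c1)[C@H](C(=O)OC)[C@@H](c1ccc(OCc3ccccc3)c(OC)c1)O2 | intermediate
12 | [(2S,3R)-trans-2-(4-benzyloxy-3-methoxyphenyl)-7-methoxy-5-(TBSO-methyl)-2,3-dihydrobenzofuran-3-yl]methanol | CC(C)(C)[Si](C)(C)OCc1cc(OC)c2c(c1)[C@H](CO)[C@@H](c1ccc(OCc3ccccc3)c(OC)c1)O2 | intermediate
13 | (2S,3R)-3-(benzyloxymethyl)-2-(4-benzyloxy-3-methoxyphenyl)-7-methoxy-5-(TBSO-methyl)-2,3-dihydrobenzofuran | CC(C)(C)[Si](C)(C)OCc1cc(OC)c2c(c1)[C@H](COCc1ccccc1)[C@@H](c1ccc(OCc3ccccc3)c(OC)c1)O2 | intermediate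
14 | [(2S,3R)-3-(benzyloxymethyl)-2-(4-benzyloxy-3-methoxyphenyl)-7-methoxy-2,3-dihydrobenzofuran-5-yl]methanol | OCc1cc(OC)c2c(c1)[C@H](COCc1ccccc1)[C@@H](c1ccc(OCc3ccccc3)c(OC)c1)O2 | intermediate
15 | (2S,3R)-3-(benzyloxymethyl)-2-(4-benzyloxy-3-methoxyphenyl)-5-(bromomethyl)-7-methoxy-2,3-dihydrobenzofuran | BrCc1cc(OC)c2c(c1)[C@H](COCc1ccccc1)[C@@H](c1ccc(OCc3ccccc3)c(OC)c1)O2 | intermediate
16 | 2-[2-(BVB-oxy)-3-methoxy-5-(TBSO-methyl)phenyl]acetic acid | OC(=O)Cc1cc(CO[Si](C)(C)C(C)(C)C)cc(OC)c1OCc1ccc(OCc2ccccc2)c(OC)c1 | intermediate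
17 | (S)-4-benzyl-1,3-oxazolidin-2-one | O=C1N[C@@H](Cc2ccccc2)CO1 | starting material
18 | mixed pivalic anhydride of 16 | CC(C)(C)C(=O)OC(=O)Cc1cc(CO[Si](C)(C)C(C)(C)C)cc(OC)c1OCc1ccc(OCc2ccccc2)c(OC)c1 | intermediate
19 | (S)-4-benzyl-3-{2-[2-(BVB-oxy)-3-methoxy-5-(TBSO-methyl)phenyl]acetyl}-1,3-oxazolidin-2-one | O=C(Cc1cc(CO[Si](C)(C)C(C)(C)C)cc(OC)c1OCc1ccc(OCc2ccccc2)c(OC)c1)N1[C@@H](Cc2ccccc2)COC1=O | intermediate
20 | 4-benzyloxy-3-methoxybenzaldehyde (O-benzylvanillin) | COc1cc(C=O)ccc1OCc1ccccc1 | starting material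
21 | (2R,3S) anti-aldol TMS ether on the (S)-auxiliary | COc1cc([C@@H](O[Si](C)(C)C)[C@H](C(=O)N2[C@@H](Cc3ccccc3)COC2=O)c2cc(CO[Si](C)(C)C(C)(C)C)cc(OC)c2OCc2ccc(OCc3ccccc3)c(OC)c2)ccc1OCc1ccccc1 | intermediate
22 | (2S,3S)-3-(4-benzyloxy-3-methoxyphenyl)-2-[2-(BVB-oxy)-3-methoxy-5-(TBSO-methyl)phenyl]-3-(trimethylsilyloxy)propan-1-ol | COc1cc([C@@H](O[Si](C)(C)C)[C@H](CO)c2cc(CO[Si](C)(C)C(C)(C)C)cc(OC)c2OCc2ccc(OCc3ccccc3)c(OC)c2)ccc1OCc1ccccc1 | intermediate
23 | (1S,2S)-1-(4-benzyloxy-3-methoxyphenyl)-2-[2-(BVB-oxy)-3-methoxy-5-(TBSO-methyl)phenyl]propane-1,3-diol | COc1cc([C@@H](O)[C@H](CO)c2cc(CO[Si](C)(C)C(C)(C)C)cc(OC)c2OCc2ccc(OCc3ccccc3)c(OC)c2)ccc1OCc1ccccc1 | intermediate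
24 | (4S,5S)-4-(4-benzyloxy-3-methoxyphenyl)-5-[2-(BVB-oxy)-3-methoxy-5-(TBSO-methyl)phenyl]-2,2-dimethyl-1,3-dioxane | COc1cc([C@H]4OC(C)(C)OC[C@@H]4c2cc(CO[Si](C)(C)C(C)(C)C)cc(OC)c2OCc2ccc(OCc3ccccc3)c(OC)c2)ccc1OCc1ccccc1 | intermediate
25 | {4-(BVB-oxy)-3-[(4S,5S)-4-(4-benzyloxy-3-methoxyphenyl)-2,2-dimethyl-1,3-dioxan-5-yl]-5-methoxyphenyl}methanol | COc1cc([C@H]4OC(C)(C)OC[C@@H]4c2cc(CO)cc(OC)c2OCc2ccc(OCc3ccccc3)c(OC)c2)ccc1OCc1ccccc1 | intermediate
26 | (4S,5S)-4-(4-benzyloxy-3-methoxyphenyl)-5-[5-(bromomethyl)-2-(BVB-oxy)-3-methoxyphenyl]-2,2-dimethyl-1,3-dioxane | COc1cc([C@H]4OC(C)(C)OC[C@@H]4c2cc(CBr)cc(OC)c2OCc2ccc(OCc3ccccc3)c(OC)c2)ccc1OCc1ccccc1 | intermediate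
27 | 4-tert-butoxy-4-oxobutanoic acid (mono-tert-butyl succinate) | CC(C)(C)OC(=O)CCC(=O)O | starting material
28 | (R)-4-benzyl-1,3-oxazolidin-2-one | O=C1N[C@H](Cc2ccccc2)CO1 | starting material
29 | mixed pivalic anhydride of 27 | CC(C)(C)OC(=O)CCC(=O)OC(=O)C(C)(C)C | intermediate
30 | tert-butyl 4-[(R)-4-benzyl-2-oxo-1,3-oxazolidin-3-yl]-4-oxobutanoate | CC(C)(C)OC(=O)CCC(=O)N1[C@H](Cc2ccccc2)COC1=O | intermediate
31 | (3R)-benzylated succinyl imide | COc1cc([C@H]4OC(C)(C)OC[C@@H]4c2cc(C[C@H](CC(=O)OC(C)(C)C)C(=O)N5[C@H](Cc6ccccc6)COC5=O)cc(OC)c2OCc2ccc(OCc3ccccc3)c(OC)c2)ccc1OCc1ccccc1 | intermediate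
32 | tert-butyl (3R)-3-(arylmethyl)-4-hydroxybutanoate | COc1cc([C@H]4OC(C)(C)OC[C@@H]4c2cc(C[C@H](CC(=O)OC(C)(C)C)CO)cc(OC)c2OCc2ccc(OCc3ccccc3)c(OC)c2)ccc1OCc1ccccc1 | intermediate
33 | (4R)-β-benzyl lactone carrying the protected diol wing | COc1cc([C@H]4OC(C)(C)OC[C@@H]4c2cc(C[C@H]5COC(=O)C5)cc(OC)c2OCc2ccc(OCc3ccccc3)c(OC)c2)ccc1OCc1ccccc1 | intermediate
34 | fully protected (3R,4R)-dibenzylbutyrolactone | COc1cc([C@H]4OC(C)(C)OC[C@@H]4c2cc(C[C@H]5COC(=O)[C@@H]5Cc5cc(OC)c6c(c5)[C@H](COCc5ccccc5)[C@@H](c5ccc(OCc7ccccc7)c(OC)c5)O6)cc(OC)c2OCc2ccc(OCc3ccccc3)c(OC)c2)ccc1OCc1ccccc1 | intermediate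
35 | benzyl-protected (1S,2S)-diol | COc1cc([C@@H](O)[C@H](CO)c2cc(C[C@H]5COC(=O)[C@@H]5Cc5cc(OC)c6c(c5)[C@H](COCc5ccccc5)[C@@H](c5ccc(OCc7ccccc7)c(OC)c5)O6)cc(OC)c2OCc2ccc(OCc3ccccc3)c(OC)c2)ccc1OCc1ccccc1 | intermediate
36 | CNP0199264.2 | COc1cc([C@@H](O)[C@H](CO)c2cc(C[C@H]3COC(=O)[C@@H]3Cc3cc(OC)c4c(c3)[C@H](CO)[C@@H](c3ccc(O)c(OC)c3)O4)cc(OC)c2O)ccc1O | target

**Step count**
Total steps: 24. Longest linear sequence: 17 (steps 1–4, 11–17, 19–24).

**Steps most likely to fail**

1. Step 6.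
- Risk: the 7-methoxy group twists the benzylic ether out of the arene plane, so the catalyst pocket may discriminate poorly between the two enantiotopic hydrogens. Carbene dimerisation may also compete at low temperature.
- Fallback: stereocontrol is moved to a covalently bound auxiliary (double stereodifferentiation).
- It sets out from acid 16. Carbodiimide esterification (EDC, DMAP, CH2Cl2) with (S)-lactic acid pyrrolidide gives the lactamide ester F1.
- Diazo transfer (p-ABSA, DBU, MeCN) gives the diazo lactamide ester F2.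
- Decomposition with Rh2(DOSP)4 in CH2Cl2, using the catalyst enantiomer that forms the matched pair for 2S, should give the trans lactamide ester F3 directly. Its diastereomers can be separated by chromatography.
- LiBH4 in THF cleaves the auxiliary ester reductively, and the route is rejoined at alcohol 12.

2. Step 13.
- Risk: anti selectivity may erode through reversible addition before silylation. Magnesium may be chelated by the ortho ether oxygen. Enolisation next to the bulky ortho group may be slow.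
- Fallback: relative configuration comes from a closed Zimmerman–Traxler transition state and absolute configuration from resolution.
- It sets out from acid 16. Double deprotonation with i-PrMgCl (2.2 equiv, THF) and addition of aldehyde 20 (Ivanov reaction) should give the anti β-hydroxy acid F4 as a racemate.
- F4 is resolved by preparative chromatography on a chiral phase.
- BH3·THF reduces the (2R,3S) acid, and the route is rejoined at diol 23.

3. Step 24.
- Risk: over-reduction, namely hydrogenolytic loss of the free benzylic hydroxyl at C7 or opening of the C2–O1 bond while the slower alkyl benzyl ether is still being cleaved.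
- Fallback: the last two operations are inverted, so that C7–O is held inside the dioxane during the reduction.
- It sets out from 34. Hydrogenolysis (H2, Pd/C, EtOAc–EtOH) gives the debenzylated acetonide F5.
- Brief hydrolysis in dilute aqueous acetic acid at or below rt returns to the route at target 36.

Further compounds
F1 | step 6 | (S)-1-oxo-1-(pyrrolidin-1-yl)propan-2-yl 2-[2-(BVB-oxy)-3-methoxy-5-(TBSO-methyl)phenyl]acetate | C[C@H](OC(=O)Cc1cc(CO[Si](C)(C)C(C)(C)C)cc(OC)c1OCc1ccc(OCc2ccccc2)c(OC)c1)C(=O)N1CCCC1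
F2 | step 6 | (S)-1-oxo-1-(pyrrolidin-1-yl)propan-2-yl 2-diazo-2-[2-(BVB-oxy)-3-methoxy-5-(TBSO-methyl)phenyl]acetate | C[C@H](OC(=O)C(=[N+]=[N-])c1cc(CO[Si](C)(C)C(C)(C)C)cc(OC)c1OCc1ccc(OCc2ccccc2)c(OC)c1)C(=O)N1CCCC1
F3 | step 6 | (S)-1-oxo-1-(pyrrolidin-1-yl)propan-2-yl (2S,3S)-trans-2-(4-benzyloxy-3-methoxyphenyl)-7-methoxy-5-(TBSO-methyl)-2,3-dihydrobenzofuran-3-carboxylate | C[C@H](OC(=O)[C@H]1c2cc(CO[Si](C)(C)C(C)(C)C)cc(OC)c2O[C@@H]1c1ccc(OCc2ccccc2)c(OC)c1)C(=O)N1CCCC1
F4 | step 13 | (2R,3S)-3-(4-benzyloxy-3-methoxyphenyl)-2-[2-(BVB-oxy)-3-methoxy-5-(TBSO-methyl)phenyl]-3-hydroxypropanoic acid (first formed as the racemate) | COc1cc([C@@H](O)[C@H](C(=O)O)c2cc(CO[Si](C)(C)C(C)(C)C)cc(OC)c2OCc2ccc(OCc3ccccc3)c(OC)c2)ccc1OCc1ccccc1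
F5 | step 24 | 7,9-O-isopropylidene derivative of the target (all benzyl-type groups removed) | COc1cc([C@H]4OC(C)(C)OC[C@@H]4c2cc(C[C@H]5COC(=O)[C@@H]5Cc5cc(OC)c6c(c5)[C@H](CO)[C@@H](c5ccc(O)c(OC)c5)O6)cc(OC)c2O)ccc1O
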